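## Structural features

The target is a flavonol: a 3,5,7-trihydroxychromen-4-one in which ring A is a phloroglucinol-type benzene ring and ring C is a 4-pyranone carrying the enolic 3-OH. C2 of ring C is bonded to C6 of a 2,2-dimethylchroman-3-ol, whose benzene ring is ring B and whose dihydropyran is ring D, so O1 of ring D lies para to the flavonol. The only stereocentre is C3 of ring D (R; OH > C2 > C4 > H). It sits between the quaternary C2 with the gem-dimethyl group and the benzylic C4 methylene, so no two stereocentres are adjacent and the centre is not enolisable. Fragile elements are the chelating 3-OH/4-C=O/5-OH array (air- and base-sensitive once unmasked), the secondary alcohol (oxidation to the ketone would erase the stereocentre) and the tertiary alkyl aryl ether O1–C2 of ring D (cleaved by strong Lewis or Brønsted acids). The real difficulty is control rather than size: ring C must close six-membered with the 5,7-oxygen pattern on the right side, the C3 oxygen must be introduced without touching the chromanol, and the lone stereocentre must be set on a ring where 5-exo and 6-endo ether closures can compete. The key step uses the fact that C4 is one carbonyl carbon between C4a of ring A and a C3–C2 unit bearing the chromanyl group, with O1 on C8a ortho to C4a. That is the atom pattern of an ortho-hydroxyaryl alkynyl ketone, hence of an ortho-iodophenol, carbon monoxide and a terminal aryl alkyne.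

## Logic of the disconnections

**19 to 18.** The two O–CH2Ph bonds at O5 and O7 are cut. Benzyl ethers leave under neutral hydrogenolysis, which the flavonol, the secondary alcohol and the tertiary ether of ring D tolerate. The gain is that the sensitive triphenol appears only in the last flask. The forward step must stop short of the C2=C3 bond and the aryl C–O bonds.

**18 to 15 (through 17 and 16).** The C3–O bond of ring C is cut and the silyl group is put back on the chromanol oxygen. C3 of a flavone is the nucleophilic carbon of a vinylogous ester, so oxygen can be delivered by electrophilic epoxidation of C2=C3 followed by acid opening towards the O1- and aryl-stabilised C2 cation. The gain is that ring C can be assembled without the C3 oxygen, which is what allows an alkyne to supply C2 and C3. The oxidant must spare the chromanol, which is why the silyl ether stays until the oxidation is over, and it must spare the benzylic C–H bonds.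

**15 to 2 + 11 + 12.** The C4a–C4, C4–C3 and O1–C2 bonds are cut. This removes ring C in one operation, divides the molecule into two fragments of similar size plus one carbon, and fixes the 5,7-pattern by where the iodine of 2 sits. The forward step must make carbonylation outrun direct aryl–alkyne coupling, must close ring C 6-endo, and must meet no free alcohol that could capture the acyl–metal intermediate.

**2 to 1.** The C–I bond is cut. The carbon between the hydroxyl and a benzyloxy group is one of two equivalent ortho positions of a strongly activated ring, so the ring A fragment comes from a catalogue phenol in one step. The demand is mono-iodination ortho to the hydroxyl and not between the two ethers.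

**11 to 10 to 8 + 9.** The C6–C(sp) bond is cut, after restoring the silyl cap on the alkyne terminus. An aryl–alkynyl bond is the standard palladium/copper disconnection, and the cap prevents double arylation. The alkyne fragment is reduced to an aryl bromide. The coupling must work on an electron-rich bromide, and the C-silyl group must later leave while the O-silyl group stays.

**8 to 7.** The O–Si bond is cut. This protection changes no skeleton, but it decides chemoselectivity twice: a free secondary alcohol would be oxidised by the dioxirane in step 9 and could be acylated in step 8. The forward step must silylate a hindered, neopentyl-type alcohol with a group that survives an amine at 120 °C and leaves by acid methanolysis.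

**7 to 6 to 5.** The C4–H bond is replaced by the C4–O bond of a cis-epoxide, and then both epoxide C–O bonds are cut. The stereocentre becomes C3 of the epoxide of a 2,2-dimethylchromene, a substrate class on which salen–manganese epoxidation is highly enantioselective, and hydride opening at benzylic C4 never touches the C3–O bond. Because the pyran ring exists before the stereocentre is made, no 5-exo/6-endo choice arises, as it would if a phenol closed onto a side-chain epoxide. The demands are catalyst-controlled facial selectivity and hydride attack at C4 only.

**5 to 3 + 4.** The C4–C4a and O1–C2 bonds are cut. A 2,2-dimethylchromene is a phenol plus a five-carbon enal equivalent, joined through an ortho-quinone methide and 6π-electrocyclisation. This reaches two catalogue compounds. The demand is ortho C-alkylation of a slightly deactivated phenol.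

## Other disconnections considered

**Alternative 1:** The cut is the C4a–C5 bond of ring A, which is unravelled to an open poly-β-carbonyl chain. In the forward step the polyenolate of methyl (E)-9-aryl-3,5,7-trioxonon-8-enoate A1 (aryl = the silylated (R)-chromanyl unit) would close by Claisen attack of C6 on the ester carbon. Enolisation would give ring A as the 2',4',6'-trihydroxychalcone A2.
- **In its favour:** ring A appears with all three oxygens in place and unprotected, from acetoacetate-type units, with no aryl halide, no palladium and no pressurised CO. The chromanyl fragment enters as a cinnamoyl unit that an aldehyde would provide.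
- **Against it here:** A1 can also close by aldol attack of C2 on the C7 ketone, by lactonisation through an enol oxygen, or by conjugate addition to its own enone, so the Claisen mode would have to be enforced by base and counter-ion. A2 is still one ring and one oxidation short of the target. Oxidative closure of a 2'-hydroxychalcone with a 6'-oxygen tends towards five-membered (aurone-type) closure, so ring A would need protecting-group adjustment first.
- **Comparison:** structurally it builds ring A and postpones ring C, whereas the chosen plan buys ring A and builds ring C. Mechanistically its regiochemistry depends on which enolate meets which carbonyl, whereas the chosen plan fixes it by the iodine of 2. The stereocentre is handled identically (a remote silyl ether), so the two are equal there. The alternative is better in needing no autoclave and no benzyl ethers on ring A. It is worse in step economy, because ring closure, C3 oxidation and deprotection all remain after A2, on top of the assembly of A1.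

**Alternative 2:** The cut is the C2'–C3' and C1'–C6' bonds of ring B. In the forward step (R)-3-(tert-butyldimethylsilyloxy)-2,2-dimethyl-3,4-dihydro-2H,5H-pyrano[3,2-c]pyran-5-one A3 would add across the alkyne of 3,5,7-tris(benzyloxy)-2-ethynylchromone A4 in a Diels–Alder reaction. Loss of CO2 from the bridged adduct would aromatise ring B and give A5.
- **In its favour:** it is highly convergent, the C3 oxygen is present from the start, and CO2 loss makes the step irreversible. The polarity matches the required orientation: the nucleophilic C3 of the pyranone should bond to the electrophilic alkyne terminus.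
- **Against it here:** 2-pyranones are reluctant dienes towards alkynes and would need prolonged heating well above 150 °C. A3 (unsubstituted at the pyranone C6 and already carrying the stereocentre) and A4 each need several steps. The stereocentre would have to be set on a non-aromatic heterocycle, for which nothing as dependable as the epoxidation of 5 is at hand.
- **Comparison:** structurally it makes ring B last through two bonds, whereas the chosen plan makes ring C through three. Mechanistically it is pericyclic and metal-free, with regiochemistry from orbital polarisation and not from a pre-placed halogen. The protecting-group load is about equal (A5 has three benzyl ethers and a silyl ether; 15 has two and one). It is better in avoiding both the dioxirane oxidation and CO. It is worse in step count and in the confidence one can place in its key step.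

**Alternative 3:** The cut is the C8a–O1 bond. In the forward step anodic oxidation of (R)-6-[3-(2,4-dimethoxyphenyl)-2-methoxy-3-oxopropanoyl]-2,2-dimethylchroman-3-yl acetate A6 would let the enol oxygen next to the chromanyl group attack the free ortho position of the dimethoxyphenyl ring. This would close ring C and give the tri-O-methyl acetate A7.
- **In its favour:** A6 would come from two simple aryl carbonyl partners by Claisen-type acylation, and the C3 oxygen is built in. The closure needs no halogen, no CO and no palladium, and ring size is enforced geometrically, so the aurone question does not arise.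
- **Against it here:** the C–O bond must form meta to both methoxy groups, the position of least positive charge in an arene radical cation, while the methoxy-bearing ortho carbon competes by ipso attack. The alkoxy-substituted ring B and the benzylic C4–H of ring D are oxidisable at similar potential. A7 ends with three methyl ethers, and their Lewis-acidic cleavage threatens the tertiary ether of ring D and the secondary alcohol. The acetate adds one more deprotection.
- **Comparison:** both plans close ring C, this one at O1–C8a only and the chosen one at O1–C2 plus two C–C bonds. The mechanism is oxidative C–H functionalisation against addition–elimination on a pre-functionalised iodide. The alternative is equal in step count up to the cyclised chromone and better in atom economy and in carrying the C3 oxygen from the start. It is worse in the end-game, where neutral hydrogenolysis is replaced by a demethylation that ring D is unlikely to tolerate.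

Key step: step 8

Remark on the chemistry: the chromanol is carried as its tert-butyldimethylsilyl ether from 8 to 17, because a free secondary alcohol would be oxidised by the dioxirane of step 9 and could be acylated by the aroylpalladium intermediate of step 8. The stereodescriptor R (O > C2 > C4 > H) is unchanged by silylation.

Assumption: 1, 3, 4, 9 and 12 are taken as catalogue compounds.

## Steps

Step 1
Reactants: 1 3,5-bis(benzyloxy)phenol
Product: 2 3,5-bis(benzyloxy)-2-iodophenol
Conditions: NIS (1.0 equiv), CH2Cl2, −40 → 0 °C, dark
Reagents that add atoms: N-iodosuccinimide, O=C1CCC(=O)N1I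
Why: Electrophilic aromatic iodination of a phloroglucinol-type ring; the two positions ortho to the free hydroxyl are equivalent and less hindered than the position flanked by two benzyloxy groups, and one equivalent at low temperature should limit a second iodination.

Step 2
Reactants: 3 4-bromophenol; 4 1,1-diethoxy-3-methylbut-2-ene
Product: 5 6-bromo-2,2-dimethyl-2H-chromene
Conditions: 3-picoline (0.25 equiv), p-xylene, reflux (ca. 140 °C), EtOH distilled off
Reagents that add atoms: none
Why: Chromenylation of a phenol with a prenal equivalent: acetal exchange, ortho C-alkylation through the unsaturated oxocarbenium ion, loss of ethanol to the ortho-quinone methide and 6π-oxa-electrocyclisation; the bromine blocks the para position, so only the two equivalent ortho sites can react.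

Step 3
Reactants: 5 6-bromo-2,2-dimethyl-2H-chromene
Product: 6 (3R,4R)-6-bromo-3,4-epoxy-2,2-dimethylchroman
Conditions: (R,R)-(salen)MnCl [(R,R)-N,N'-bis(3,5-di-tert-butylsalicylidene)cyclohexane-1,2-diaminomanganese chloride] (3 mol %), 4-phenylpyridine N-oxide (0.2 equiv), aq. NaOCl (pH 11.3, Na2HPO4), CH2Cl2, 0 °C
Reagents that add atoms: sodium hypochlorite, [Na+].[O-]Cl
Why: Jacobsen epoxidation of a cis-disubstituted conjugated olefin, for which 2,2-dimethylchromenes are among the best substrates; the (R,R)-ligand is expected to steer side-on approach of the olefin to the oxomanganese species so that oxygen arrives on the face giving the (3R,4R)-epoxide, which sets C3.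

Step 4
Reactants: 6 (3R,4R)-6-bromo-3,4-epoxy-2,2-dimethylchroman
Product: 7 (R)-6-bromo-2,2-dimethylchroman-3-ol
Conditions: LiAlH4 (1.0 equiv), THF, 0 °C; aqueous NaOH work-up
Reagents that add atoms: none
Why: SN2 opening of the epoxide by hydride at the benzylic C4, since C3 is shielded by the adjacent quaternary C2; the C3–O bond is never broken, so the configuration set in step 3 is retained as R, and the aryl bromide should be inert to LiAlH4 at 0 °C.

Step 5
Reactants: 7 (R)-6-bromo-2,2-dimethylchroman-3-ol
Product: 8 (R)-[(6-bromo-2,2-dimethylchroman-3-yl)oxy](tert-butyl)dimethylsilane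
Conditions: TBSOTf (1.3 equiv), 2,6-lutidine (2 equiv), CH2Cl2, 0 °C → rt
Reagents that add atoms: tert-butyldimethylsilyl triflate, CC(C)(C)[Si](C)(C)OS(=O)(=O)C(F)(F)F
Why: Silylation of a secondary alcohol; the silyl triflate is chosen because the hydroxyl is neopentyl-like, and the resulting ether is stable to amines, carbonate and dioxirane but leaves under acid methanolysis.

Step 6
Reactants: 8 (R)-[(6-bromo-2,2-dimethylchroman-3-yl)oxy](tert-butyl)dimethylsilane; 9 ethynyltrimethylsilane
Product: 10 (R)-tert-butyldimethyl{[2,2-dimethyl-6-(trimethylsilylethynyl)chroman-3-yl]oxy}silane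
Conditions: PdCl2(PhCN)2 (3 mol %), [HP(t-Bu)3]BF4 (6 mol %), CuI (2 mol %), i-Pr2NH, 1,4-dioxane, rt → 40 °C
Reagents that add atoms: none
Why: Sonogashira coupling; the bulky electron-rich phosphine lets zerovalent palladium insert into the electron-rich (para-alkoxy) aryl bromide at low temperature, and the silyl cap on the alkyne prevents a second arylation.

Step 7
Reactants: 10 (R)-tert-butyldimethyl{[2,2-dimethyl-6-(trimethylsilylethynyl)chroman-3-yl]oxy}silane
Product: 11 (R)-tert-butyl[(6-ethynyl-2,2-dimethylchroman-3-yl)oxy]dimethylsilane
Conditions: K2CO3 (0.2 equiv), MeOH/THF, rt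
Reagents that add atoms: none
Why: Methoxide-catalysed protodesilylation of the alkynyl C–Si bond; the hindered secondary O-silyl ether is not cleaved under these conditions.

Step 8
Reactants: 2 3,5-bis(benzyloxy)-2-iodophenol; 11 (R)-tert-butyl[(6-ethynyl-2,2-dimethylchroman-3-yl)oxy]dimethylsilane; 12 carbon monoxide
Product: 15 5,7-bis(benzyloxy)-2-[(R)-3-(tert-butyldimethylsilyloxy)-2,2-dimethylchroman-6-yl]-4H-chromen-4-one, via hydroxyaryl ynone 13 (not isolated), via diethylaminoenone 14 (not isolated)
Conditions: 2 (1.2 equiv), 11 (1.0 equiv), PdCl2(PPh3)2 (5 mol %), Et2NH (solvent), CO (20 bar), 120 °C, autoclave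
Reagents that add atoms: none
Why: Zerovalent palladium, formed in the flask from PdCl2(PPh3)2, inserts into the C–I bond of 2 and CO insertion gives an aroylpalladium iodide; amine-assisted transfer of the alkynyl group of 11 and reductive elimination then give ynone 13, which creates the C4a–C4 and C4–C3 bonds. Diethylamine adds to 13 in conjugate fashion to give enaminone 14, and the ortho-phenol adds to its β-carbon and expels the amine, which forms O1–C2. The closest known reaction type is the carbonylative Sonogashira coupling of ortho-iodophenols with terminal alkynes with cyclisation to chromones in a secondary amine. Ring C closes 6-endo-trig by addition–elimination on 14, which bypasses the 5-exo-dig attack on the free ynone that would lead to an aurone. No stereocentre is formed; the existing C3 centre of ring D is remote, not enolisable and silylated, so it should pass unchanged. Carbonylative coupling is favoured over direct coupling by the CO pressure, the absence of copper and the relief of strain when CO inserts into the di-ortho-substituted arylpalladium species. The 5,7-oxygen pattern is fixed because the iodine of 2 lies between the hydroxyl and one benzyloxy group. The silyl ether removes the only alcohol that could capture the aroylpalladium intermediate as an ester.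

Step 9
Reactants: 15 5,7-bis(benzyloxy)-2-[(R)-3-(tert-butyldimethylsilyloxy)-2,2-dimethylchroman-6-yl]-4H-chromen-4-one
Product: 18 5,7-bis(benzyloxy)-3-hydroxy-2-[(R)-3-hydroxy-2,2-dimethylchroman-6-yl]-4H-chromen-4-one, via flavone epoxide 16 (not isolated), via silylated flavonol 17 (not isolated)
Conditions: DMDO (ca. 0.07 M in acetone, 3 equiv), CH2Cl2, 0 °C → rt; evaporate; TsOH·H2O (0.1 equiv), CH2Cl2, rt; then MeOH, TsOH·H2O (1 equiv), 40 °C
Reagents that add atoms: dimethyldioxirane, CC1(C)OO1
Why: Electrophilic epoxidation of the C2=C3 bond of the flavone by the dioxirane gives the acid-labile epoxide 16, which opens under acid at C2 (cation stabilised by O1 and the aryl group) and loses H3 to give the enol 17; acid methanolysis then removes the silyl ether, which until then keeps the secondary alcohol from being oxidised to the ketone. The epoxide stereocentres are uncontrolled and disappear when ring C re-aromatises.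

Step 10
Reactants: 18 5,7-bis(benzyloxy)-3-hydroxy-2-[(R)-3-hydroxy-2,2-dimethylchroman-6-yl]-4H-chromen-4-one
Product: 19 3,5,7-trihydroxy-2-[(R)-3-hydroxy-2,2-dimethylchroman-6-yl]-4H-chromen-4-one
Conditions: H2 (1 atm), 10% Pd/C, THF/MeOH, rt
Reagents that add atoms: none
Why: Hydrogenolysis of the two aryl benzyl ethers under neutral conditions; the flavonol C2=C3 bond, the aryl C–O bonds of ring D and the chromanol are not expected to react at atmospheric pressure, and the stereocentre is untouched.

## Compound list

1 | 3,5-bis(benzyloxy)phenol | Oc1cc(OCc2ccccc2)cc(OCc2ccccc2)c1 | starting material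
2 | 3,5-bis(benzyloxy)-2-iodophenol | Oc1cc(OCc2ccccc2)cc(OCc2ccccc2)c1I | intermediate
3 | 4-bromophenol | Oc1ccc(Br)cc1 | starting material
4 | 1,1-diethoxy-3-methylbut-2-ene (3-methylbut-2-enal diethyl acetal) | CCOC(OCC)C=C(C)C | starting material
5 | 6-bromo-2,2-dimethyl-2H-chromene | CC1(C)C=Cc2cc(Br)ccc2O1 | intermediate
6 | (3R,4R)-6-bromo-3,4-epoxy-2,2-dimethylchroman [(1aR,7bR)-6-bromo-2,2-dimethyl-1a,7b-dihydro-2H-oxireno[2,3-c]chromene] | CC1(C)Oc2ccc(Br)cc2[C@H]2O[C@@H]12 | intermediate
7 | (R)-6-bromo-2,2-dimethylchroman-3-ol | CC1(C)Oc2ccc(Br)cc2C[C@H]1O | intermediate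
8 | (R)-[(6-bromo-2,2-dimethylchroman-3-yl)oxy](tert-butyl)dimethylsilane | CC1(C)Oc2ccc(Br)cc2C[C@H]1O[Si](C)(C)C(C)(C)C | intermediate
9 | ethynyltrimethylsilane | C#C[Si](C)(C)C | starting material
10 | (R)-tert-butyldimethyl{[2,2-dimethyl-6-(trimethylsilylethynyl)chroman-3-yl]oxy}silane | CC1(C)Oc2ccc(C#C[Si](C)(C)C)cc2C[C@H]1O[Si](C)(C)C(C)(C)C | intermediate
11 | (R)-tert-butyl[(6-ethynyl-2,2-dimethylchroman-3-yl)oxy]dimethylsilane | CC1(C)Oc2ccc(C#C)cc2C[C@H]1O[Si](C)(C)C(C)(C)C | intermediate
12 | carbon monoxide | [C-]#[O+] | starting material
13 | 1-[2,4-bis(benzyloxy)-6-hydroxyphenyl]-3-[(R)-3-(tert-butyldimethylsilyloxy)-2,2-dimethylchroman-6-yl]prop-2-yn-1-one | O=C(C#Cc1ccc2OC(C)(C)[C@H](O[Si](C)(C)C(C)(C)C)Cc2c1)c1c(O)cc(OCc2ccccc2)cc1OCc1ccccc1 | intermediate (not isolated)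
14 | (E)-1-[2,4-bis(benzyloxy)-6-hydroxyphenyl]-3-(diethylamino)-3-[(R)-3-(tert-butyldimethylsilyloxy)-2,2-dimethylchroman-6-yl]prop-2-en-1-one | O=C(/C=C(/N(CC)CC)c1ccc2OC(C)(C)[C@H](O[Si](C)(C)C(C)(C)C)Cc2c1)c1c(O)cc(OCc2ccccc2)cc1OCc1ccccc1 | intermediate (not isolated)
15 | 5,7-bis(benzyloxy)-2-[(R)-3-(tert-butyldimethylsilyloxy)-2,2-dimethylchroman-6-yl]-4H-chromen-4-one | CC1(C)Oc2ccc(cc2C[C@H]1O[Si](C)(C)C(C)(C)C)-c1cc(=O)c2c(OCc3ccccc3)cc(OCc3ccccc3)cc2o1 | intermediate
16 | 5,7-bis(benzyloxy)-2-[(R)-3-(tert-butyldimethylsilyloxy)-2,2-dimethylchroman-6-yl]-2,3-epoxy-2,3-dihydro-4H-chromen-4-one (both epoxide diastereomers; epoxide centres not controlled) | CC1(C)Oc2ccc(cc2C[C@H]1O[Si](C)(C)C(C)(C)C)C12OC1C(=O)c1c(OCc3ccccc3)cc(OCc3ccccc3)cc1O2 | intermediate (not isolated)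
17 | 5,7-bis(benzyloxy)-3-hydroxy-2-[(R)-3-(tert-butyldimethylsilyloxy)-2,2-dimethylchroman-6-yl]-4H-chromen-4-one | CC1(C)Oc2ccc(cc2C[C@H]1O[Si](C)(C)C(C)(C)C)-c1oc2cc(OCc3ccccc3)cc(OCc3ccccc3)c2c(=O)c1O | intermediate (not isolated)
18 | 5,7-bis(benzyloxy)-3-hydroxy-2-[(R)-3-hydroxy-2,2-dimethylchroman-6-yl]-4H-chromen-4-one | CC1(C)Oc2ccc(cc2C[C@H]1O)-c1oc2cc(OCc3ccccc3)cc(OCc3ccccc3)c2c(=O)c1O | intermediate
19 | 3,5,7-trihydroxy-2-[(R)-3-hydroxy-2,2-dimethylchroman-6-yl]-4H-chromen-4-one | CC1(C)Oc2ccc(-c3oc4cc(O)cc(O)c4c(=O)c3O)cc2C[C@H]1O | target

## Step count and least certain steps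

Total step count: 10 (step 1 for the ring A fragment, steps 2–7 for the alkyne, steps 8–10 after convergence).
Longest linear sequence: 9 steps (steps 2–10, from 3 to 19).

**Step 8 (key step).** The likely failures are three. Direct aryl–alkyne coupling followed by furan closure could occur if CO insertion lags. Diethylamine could capture the aroylpalladium intermediate (aminocarbonylation), because alkynyl transfer to a doubly ortho-flanked acyl group may be slow. Oxidative addition into the electron-rich, hindered iodide may itself be sluggish.
Fallback (no palladium, no CO), setting out from 1 and 11 and returning at 13: magnesium-mediated ortho-formylation of 1 (MgCl2, Et3N, paraformaldehyde, MeCN, reflux) would give 2,4-bis(benzyloxy)-6-hydroxybenzaldehyde F1. Its lithium phenoxide (LiN(SiMe3)2, THF, −78 °C) would be treated with the lithium acetylide of 11 (n-BuLi, THF, −78 → 0 °C) to give 3,5-bis(benzyloxy)-2-{1-hydroxy-3-[(R)-3-(tert-butyldimethylsilyloxy)-2,2-dimethylchroman-6-yl]prop-2-yn-1-yl}phenol F2. Oxidation of F2 with MnO2 in CH2Cl2 would give 13, which on warming in Et2NH/EtOH should close through 14 to 15.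

**Step 1.** Iodination could occur at the position between the two benzyloxy groups, or a second time, because all three free ring positions are strongly activated.
Fallback (directed ortho-metalation), setting out from 1 and returning at 2: carbamoylation (Et2NCOCl, NaH, THF) would give 3,5-bis(benzyloxy)phenyl diethylcarbamate F3. Lithiation between the carbamate and a benzyloxy group (s-BuLi, TMEDA, THF, −78 °C) and quenching with I2 would give 3,5-bis(benzyloxy)-2-iodophenyl diethylcarbamate F4. Hydrolysis (KOH, EtOH/H2O, reflux) would return 2.

**Step 2.** Ortho C-alkylation of the bromine-deactivated phenol may be slow, leaving acetal-exchange products that do not go on to the quinone methide, and the chromene may oligomerise on prolonged heating.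
Fallback (aromatic Claisen route), setting out from 3 and returning at 5: O-alkylation with 3-chloro-3-methylbut-1-yne (K2CO3, KI, CuI cat., acetone, reflux) would give 1-bromo-4-[(2-methylbut-3-yn-2-yl)oxy]benzene F5. Heating F5 in N,N-diethylaniline at about 190 °C should give 5 by propargyl Claisen rearrangement, 1,5-hydrogen shift and 6π-electrocyclisation.

**Step 4.** Hydride could be delivered to C3 instead of C4, bromine could be lost reductively if the mixture warms, and the acid-sensitive benzylic epoxide could open on handling before reduction.
Fallback (side-chain epoxide, no epoxide reduction), setting out from 3 and returning at 7: ortho C-prenylation of the sodium phenoxide (NaH, prenyl bromide, toluene, rt) would give 4-bromo-2-(3-methylbut-2-en-1-yl)phenol F6. Silylation (TBSCl, imidazole, DMF) would give [4-bromo-2-(3-methylbut-2-en-1-yl)phenoxy](tert-butyl)dimethylsilane F7. Shi epoxidation with the D-fructose-derived ketone (KHSO5 as 2KHSO5·KHSO4·K2SO4, K2CO3, MeCN/dimethoxymethane/H2O, 0 °C) would give tert-butyl{4-bromo-2-[((2R)-3,3-dimethyloxiran-2-yl)methyl]phenoxy}dimethylsilane F8. Buffered desilylation (Bu4NF, AcOH, THF, 0 °C) would give (R)-4-bromo-2-[(3,3-dimethyloxiran-2-yl)methyl]phenol F9. Camphorsulfonic acid in CH2Cl2 at 0 °C should then close F9 6-endo at the tertiary epoxide carbon, with the carbinol configuration retained, to give 7. This route has its own 5-exo/6-endo risk, which is why it is the fallback and not the main line.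

**Step 9.** Epoxidation of the electron-poor C2=C3 bond is slow, so the dioxirane may attack the benzylic C–H bonds of the benzyl ethers or the C–H next to the silyloxy group instead. The epoxide may also be trapped by methanol if the alcohol is added before the acid opening is complete.
Fallback (C3 metalation, no dioxirane), setting out from 15 and returning at 17: deprotonation at C3 (LiN(i-Pr)2, THF, −78 °C) and trapping with B(OMe)3 would give dimethyl {5,7-bis(benzyloxy)-2-[(R)-3-(tert-butyldimethylsilyloxy)-2,2-dimethylchroman-6-yl]-4-oxo-4H-chromen-3-yl}boronate F10. Oxidation with H2O2/AcOH would give 17, which is desilylated with TsOH·H2O in MeOH as in step 9 to give 18.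

## Further compounds

F1 | step 8 | 2,4-bis(benzyloxy)-6-hydroxybenzaldehyde | O=Cc1c(O)cc(OCc2ccccc2)cc1OCc1ccccc1
F2 | step 8 | 3,5-bis(benzyloxy)-2-{1-hydroxy-3-[(R)-3-(tert-butyldimethylsilyloxy)-2,2-dimethylchroman-6-yl]prop-2-yn-1-yl}phenol (both carbinol epimers) | OC(C#Cc1ccc2OC(C)(C)[C@H](O[Si](C)(C)C(C)(C)C)Cc2c1)c1c(O)cc(OCc2ccccc2)cc1OCc1ccccc1
F3 | step 1 | 3,5-bis(benzyloxy)phenyl diethylcarbamate | CCN(CC)C(=O)Oc1cc(OCc2ccccc2)cc(OCc2ccccc2)c1
F4 | step 1 | 3,5-bis(benzyloxy)-2-iodophenyl diethylcarbamate | CCN(CC)C(=O)Oc1cc(OCc2ccccc2)cc(OCc2ccccc2)c1I
F5 | step 2 | 1-bromo-4-[(2-methylbut-3-yn-2-yl)oxy]benzene | CC(C)(C#C)Oc1ccc(Br)cc1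
F6 | step 4 | 4-bromo-2-(3-methylbut-2-en-1-yl)phenol | CC(C)=CCc1cc(Br)ccc1O
F7 | step 4 | [4-bromo-2-(3-methylbut-2-en-1-yl)phenoxy](tert-butyl)dimethylsilane | CC(C)=CCc1cc(Br)ccc1O[Si](C)(C)C(C)(C)C
F8 | step 4 | tert-butyl{4-bromo-2-[((2R)-3,3-dimethyloxiran-2-yl)methyl]phenoxy}dimethylsilane | CC1(C)O[C@@H]1Cc1cc(Br)ccc1O[Si](C)(C)C(C)(C)C
F9 | step 4 | (R)-4-bromo-2-[(3,3-dimethyloxiran-2-yl)methyl]phenol | CC1(C)O[C@@H]1Cc1cc(Br)ccc1O
F10 | step 9 | dimethyl {5,7-bis(benzyloxy)-2-[(R)-3-(tert-butyldimethylsilyloxy)-2,2-dimethylchroman-6-yl]-4-oxo-4H-chromen-3-yl}boronate | CC1(C)Oc2ccc(cc2C[C@H]1O[Si](C)(C)C(C)(C)C)-c1oc2cc(OCc3ccccc3)cc(OCc3ccccc3)c2c(=O)c1B(OC)OC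
A1 | alternative 1 | methyl (E)-9-[(R)-3-(tert-butyldimethylsilyloxy)-2,2-dimethylchroman-6-yl]-3,5,7-trioxonon-8-enoate | COC(=O)CC(=O)CC(=O)CC(=O)/C=C/c1ccc2OC(C)(C)[C@H](O[Si](C)(C)C(C)(C)C)Cc2c1
A2 | alternative 1 | (E)-3-[(R)-3-(tert-butyldimethylsilyloxy)-2,2-dimethylchroman-6-yl]-1-(2,4,6-trihydroxyphenyl)prop-2-en-1-one | O=C(/C=C/c1ccc2OC(C)(C)[C@H](O[Si](C)(C)C(C)(C)C)Cc2c1)c1c(O)cc(O)cc1O
A3 | alternative 2 | (R)-3-(tert-butyldimethylsilyloxy)-2,2-dimethyl-3,4-dihydro-2H,5H-pyrano[3,2-c]pyran-5-one | O=C1OC=CC2=C1C[C@@H](O[Si](C)(C)C(C)(C)C)C(C)(C)O2
A4 | alternative 2 | 3,5,7-tris(benzyloxy)-2-ethynyl-4H-chromen-4-one | C#Cc1oc2cc(OCc3ccccc3)cc(OCc3ccccc3)c2c(=O)c1OCc1ccccc1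
A5 | alternative 2 | 3,5,7-tris(benzyloxy)-2-[(R)-3-(tert-butyldimethylsilyloxy)-2,2-dimethylchroman-6-yl]-4H-chromen-4-one | CC1(C)Oc2ccc(cc2C[C@H]1O[Si](C)(C)C(C)(C)C)-c1oc2cc(OCc3ccccc3)cc(OCc3ccccc3)c2c(=O)c1OCc1ccccc1
A6 | alternative 3 | (R)-6-[3-(2,4-dimethoxyphenyl)-2-methoxy-3-oxopropanoyl]-2,2-dimethylchroman-3-yl acetate | COC(C(=O)c1ccc(OC)cc1OC)C(=O)c1ccc2OC(C)(C)[C@H](OC(C)=O)Cc2c1
A7 | alternative 3 | (R)-2,2-dimethyl-6-(3,5,7-trimethoxy-4-oxo-4H-chromen-2-yl)chroman-3-yl acetate | CC(=O)O[C@@H]1Cc2cc(ccc2OC1(C)C)-c1oc2cc(OC)cc(OC)c2c(=O)c1OC
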